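Atom numbers used throughout: ring B is O–C2–C3–C4–C5–C6–C7 with C1 the bromomethylene carbon on C2; ring A is C6–C7–C8–C9–C10–C11. The route departs from the ionone-type starting material one might expect for diene 9: C6 is set by a catalytic desymmetrisation instead of a terpenoid resolution, which saves about five steps. None of the steps has been run; the last four steps carry most of the risk.

## The problem

Compound 24 is a trans-fused bicycle in which cyclohexane ring A shares the C6–C7 bond with oxepane ring B: C7 is fully substituted and carries the ring oxygen and an axial methyl group, C11 is a gem-dimethyl carbon, and C10 carries an equatorial bromine. Five stereocentres (3R, 4R, 6S, 7S, 10S) and the (E) geometry at C1=C2 have to be secured. C6 is the root of control: it can direct oxygen to C7 on the opposite face, and once C6 and C7 are fixed the trans-fused chair makes the equatorial C10 bromine the thermodynamic one and lets the axial C7 methyl group shield the β face of ring B, so only C6 needs absolute control. The C10 bromide is secondary and neopentyl, which rules out displacement and calls for a bond-forming event under thermodynamic control. The bromo enol ether next to a trisubstituted epoxide hydrolyses, ionises and over-oxidises easily, and its (E) isomer is the crowded one because bromine faces the quaternary C3; this array must come last, under neutral conditions, and its geometry is better obtained by choosing between two bromines than by introducing one. The feature that opens the route lies in ring A: the ether carbon C7 and the bromine-bearing C10 are 1,4-related with only C8 and C9 between them, C7 has no hydrogen and C10 has one, which is what remains when dioxygen adds across a C7=C8–C9=C10 diene and the peroxide is isomerised by base. A second feature serves ring B: a four-carbon branch on C6 ending in a methyl ketone (C5, C4, C2, C1) closes with the C7 hydroxyl to a six-membered enol ether, into which the missing carbon C3 and its methyl group can be inserted as a carbene.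

## Retrosynthesis

**24 ⇒ 23 (C1–H traced back to C1–Br).** The bromine that must stay in 24 faces the quaternary C3. Bromination–elimination of an exocyclic enol ether puts the halogen on the open side, next to the ring oxygen, and would give the wrong isomer. The last bond formed is therefore a C1–H bond, made from the second C1–Br bond of the 1,1-dibromide 23. The forward hydrogenolysis only has to tell an exposed C–Br bond from a hindered one, and must leave the alkenyl epoxide and the C10 bromide alone.

**23 ⇒ 22 (C3–O and C4–O).** The epoxide is removed to diene 22. Oxidising at the dibromide stage is deliberate: two halogens make the enol ether the poorer nucleophile, so an electrophilic oxidant is steered to C3=C4, whereas the unbrominated or monobrominated dienes would react at the enol ether. The forward step must attack the α face; the axial C7 methyl group over the β face is the control element.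

**22 ⇒ 20 (both C1–Br bonds).** Both halogens are taken off C1 to leave the exocyclic enol ether 20, with monobromide 21 as a transient. C1 is the terminus of a 2-alkoxydiene and the one position whose attack gives a cation stabilised by oxygen and by C3=C4. The forward bromination–dehydrobromination, run twice, is asked to stay at C1.

**20 ⇒ 18 (C2–C3 and C3–C4).** Removing C3 with its methyl group contracts ring B to the six-membered enol ether 18. Forward, a carbenoid bearing methyl and chlorine adds to C2=C4 to give 19, which opens to a seven-membered oxygen-stabilised allyl cation and loses a proton from the C2 methyl group. Direct seven-membered closure by a tertiary alcohol is slow and gives no control of the double-bond position; this cut uses the ring size that forms by itself and adds the missing carbon afterwards. It delivers the C3 methyl group, C3=C4 and the exocyclic C1=C2 in one operation. The demand is regiochemical: proton loss at C1, not C5.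

**18 ⇒ 16 (O–C2).** Opening the enol ether gives hydroxy ketone 17 and, with the ketone masked, dioxolane 16. The precursor is monocyclic and all its stereocentres sit in ring A. Forward, this is acetal hydrolysis and cyclodehydration.

**16 ⇒ 15 ⇒ 14 ⇒ 13 ⇒ 12 (C10–H and C9–H, then C10–Br, then C8–H and C9–H).** Because substitution at C10 is excluded, 16 is traced to vinyl bromide 15 by radical hydrogenation under thermodynamic control. 15 comes from enol triflate 14 by halide exchange, 14 from ketone 13 (which can enolise only towards C9), and 13 from enone 12 by saturation of C8=C9. Each forward step is asked only for chemoselectivity; the C10 configuration follows from the ring.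

**12 ⇒ 9 + 10 (C7–O and C10–O).** Both ring-A oxygens are removed at once to homoannular diene 9 and dioxygen 10, through endoperoxide 11. Hydration or epoxide opening at C7 lacks regiocontrol, and a methyl nucleophile added to a C7 ketone would enter equatorially and give the wrong C7 epimer. The cycloaddition fixes the C7 oxygen trans to the C6 branch, and the fragmentation is forced by the absence of hydrogen at C7. Diene 9 has one stereocentre and no heteroatom in ring A.

**9 ⇒ 8 ⇒ 7 ⇒ 6 (C8–H, then C7–CH3).** The diene is traced to dienyl triflate 8, then to α′-methyl enone 7, then to enone 6. Dehydration of an allylic alcohol gives double-bond mixtures, and a sulfonylhydrazone elimination has no secondary α′-hydrogen to use once the C7 methyl group is in place. The enolate route is regiospecific because C11 is quaternary and only C7 can be deprotonated.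

**6 ⇒ 2 + 3 (C6–C5).** Cutting the branch from C6 gives the achiral dienone 2 and the four-carbon bromide 3, used through 4 and 5. A resolved monocyclic norterpenoid ketone could supply the same skeleton, but it would need a resolution, side-chain reduction, acetalisation and allylic oxidation. The catalytic desymmetrisation reaches the same pattern in fewer steps and wastes no enantiomer. The forward step must select one of two enantiotopic faces of a β-carbon next to a quaternary centre.

**2 ⇒ 1 (C–H bonds at the α′ and β′ carbons).** Dienone 2 comes from commercial enone 1 by dehydrogenation.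

## Roads not taken

**Alternative 1:** The cut removes the ring oxygen between C7 and C2 and reveals the carbocyclic α,β-epoxy decalone A2. Forward, CF3CO3H buffered with Na2HPO4 inserts oxygen on the C7 side (Baeyer–Villiger oxidation) and gives the epoxy ε-lactone A1.
- Merits: the fully alkylated C7 migrates in preference to the electron-poor epoxide carbon and does so with retention. The epoxide is in place before any enol ether exists, and ring B is formed without a cyclisation.
- Weak points: A2 is a brominated trans-decalone with the neopentyl equatorial bromide already installed, so the C10 problem is only moved to an earlier, unspecified stage. The peracid is acidic towards the epoxide. The lactone carbonyl, flanked by the quaternary epoxide carbon, must still become the (E)-bromomethylene by olefination of a hindered lactone and selective monoreduction.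
- Comparison: for the late stage this road is better than the chosen one, because it avoids a cationic ring expansion with a regiochemical choice and the oxidation of a diene. The chosen plan sets against it catalytic access to the single enantiomer from an achiral dienone, placement of both ring-A oxygens in one step, and a solution to the C10 bromide that A2 presupposes.

**Alternative 2:** The cut goes through ring A at C11–CH3 and C6–C5. Forward, Me2CuLi adds to the β-carbon of the enantiopure silyloxy enone A4 anti to the silyloxy group, and the enolate is alkylated at C6 with a haloacetate to give keto ester A3.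
- Merits: it is convergent, the absolute configuration comes from a known type of hydroxy enone, and C6 and C10 are related at an early stage.
- Weak points: the enolate is alkylated beside a freshly made quaternary carbon, which is slow. The C7 ketone must then accept a methyl group axially, syn to the axial C11 methyl group; small carbon nucleophiles enter equatorially and would give the wrong C7 epimer. The C10 oxygen is on the face the bromine must occupy, so it cannot be displaced and has to pass through the ketone anyway. The two-carbon arm needs four more carbons before ring B can close.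
- Comparison: it is better in convergence. The chosen plan sets against it that C7 is made by oxygen delivery from the correct face, not by carbon delivery from the wrong one, and that the branch of 9 already holds four of the six ring-B carbons.

**Alternative 3:** The cut is C2–C3 together with C1–Br. Forward, [Br(collidine)2]PF6 brominates the vinyl ether of A6 at C1, the C2 oxocarbenium ion is captured at the silicon-bearing carbon of the (Z)-vinylsilane, and loss of silicon leaves C3=C4 in oxepene A5.
- Merits: ring B, the C1–Br bond and a regiodefined C3=C4 bond form in one mild step.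
- Weak points: A5 has a saturated C2 bearing CH2Br, so reaching the target requires a dehydrogenation across C1–C2 with (E) control, for which no clean method is at hand, and the C2 stereocentre is made only to be destroyed. A6 already contains the C7 carbinol, its hindered vinyl ether and the C10 bromide, so ring A remains unsolved.
- Comparison: as a ring-B closure it is at least as secure as the carbene ring expansion chosen here. The chosen plan sets against it the correct oxidation level at C1–C2 directly from the ring expansion, control of the bromide geometry through the dibromide, and a defined origin for ring A.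

Key step: step 6

## Route

Assumption: the (S,R,R)-phosphoramidite is taken to deliver the alkyl group to dienone 2 in the same facial sense in which it gives (S)-3-alkylcyclohexanones from cyclohex-2-enone, which corresponds to (5R)-6; if the sense is reversed, the mirror-image ligand is used and nothing else changes.

Locants C1–C11 in the Why lines are those of the target.

Step 1
Reactants: 1 4,4-dimethylcyclohex-2-en-1-one
Product: 2 4,4-dimethylcyclohexa-2,5-dien-1-one
Conditions: DDQ, 1,4-dioxane, reflux
Reagents that add atoms: none
Why: Quinone dehydrogenation of a 4,4-disubstituted cyclohexenone to the cross-conjugated dienone (hydride abstraction from the dienol, then proton loss); the quaternary carbon prevents aromatisation.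

Step 2
Reactants: 2 4,4-dimethylcyclohexa-2,5-dien-1-one; 3 2-(2-bromoethyl)-2-methyl-1,3-dioxolane
Product: 6 (5R)-4,4-dimethyl-5-[2-(2-methyl-1,3-dioxolan-2-yl)ethyl]cyclohex-2-en-1-one, via Grignard reagent 4 (not isolated), via dialkylzinc 5 (not isolated)
Conditions: 3, Mg, THF, 25 °C; ZnCl2 (0.5 equiv), then 1,4-dioxane, filtration; 2, Cu(OTf)2 (2 mol%), (S,R,R)-phosphoramidite [(S)-binaphthyl-2,2'-diyl N,N-bis((R)-1-phenylethyl)phosphoramidite, 4 mol%], toluene, −30 °C; aq. NH4Cl
Reagents that add atoms: none
Why: Copper–phosphoramidite-catalysed conjugate addition of a dialkylzinc desymmetrises the dienone: the chiral copper species selects one of the two enantiotopic faces of a β-carbon and forms the C6–C5 bond beside the quaternary carbon, setting the one stereocentre on which all later ones depend. Acetal-bearing dialkylzincs are accepted in this reaction, and the magnesium halide is precipitated because it promotes a racemic background addition.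

Step 3
Reactants: 6 (5R)-4,4-dimethyl-5-[2-(2-methyl-1,3-dioxolan-2-yl)ethyl]cyclohex-2-en-1-one
Product: 7 (5R)-4,4,6-trimethyl-5-[2-(2-methyl-1,3-dioxolan-2-yl)ethyl]cyclohex-2-en-1-one (both epimers at the new methyl-bearing carbon)
Conditions: LiN(iPr)2, THF, −78 °C; MeI, −78 → −20 °C
Reagents that add atoms: iodomethane, CI
Why: Kinetic deprotonation can occur only at the α′-methylene C7 because the γ-carbon C11 is quaternary, and the lithium enolate is C-methylated (enolate alkylation). The configuration of the new centre is irrelevant since C7 becomes trigonal in the next step; C6 is β to the carbonyl and cannot epimerise.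

Step 4
Reactants: 7 (5R)-4,4,6-trimethyl-5-[2-(2-methyl-1,3-dioxolan-2-yl)ethyl]cyclohex-2-en-1-one
Product: 8 (3S)-2,4,4-trimethyl-3-[2-(2-methyl-1,3-dioxolan-2-yl)ethyl]cyclohexa-1,5-dien-1-yl trifluoromethanesulfonate
Conditions: KN(SiMe3)2, THF, −78 °C; PhNTf2, −78 → 0 °C
Reagents that add atoms: N-phenylbis(trifluoromethanesulfonimide), O=S(=O)(N(c1ccccc1)S(=O)(=O)C(F)(F)F)C(F)(F)F
Why: The remaining α′-hydrogen at C7 is the only acidic one, so the cross-conjugated dienolate forms regiospecifically and is O-sulfonylated (enol triflate formation), fixing the double bonds at C7=C8 and C9=C10.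

Step 5
Reactants: 8 (3S)-2,4,4-trimethyl-3-[2-(2-methyl-1,3-dioxolan-2-yl)ethyl]cyclohexa-1,5-dien-1-yl trifluoromethanesulfonate
Product: 9 2-methyl-2-{2-[(1R)-2,6,6-trimethylcyclohexa-2,4-dien-1-yl]ethyl}-1,3-dioxolane
Conditions: Pd(OAc)2 (5 mol%), PPh3 (10 mol%), HCO2H, Bu3N, DMF, 40 °C
Reagents that add atoms: none
Why: Palladium-catalysed formate reduction of an alkenyl triflate (oxidative addition, formate exchange, decarboxylation, reductive elimination) replaces the triflate by hydrogen without moving the double bonds. The low temperature avoids a thermal 1,5-hydrogen shift that would erase C6.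

Step 6
Reactants: 9 2-methyl-2-{2-[(1R)-2,6,6-trimethylcyclohexa-2,4-dien-1-yl]ethyl}-1,3-dioxolane; 10 dioxygen
Product: 12 (4S,5S)-4-hydroxy-4,6,6-trimethyl-5-[2-(2-methyl-1,3-dioxolan-2-yl)ethyl]cyclohex-2-en-1-one, via endoperoxide 11 (not isolated)
Conditions: O2, tetraphenylporphyrin (1 mol%), visible light, CH2Cl2, −20 °C; then Et3N, 0 °C → rt
Reagents that add atoms: none
Why: Photosensitised (singlet) dioxygen adds suprafacially across C7 and C10 of the cisoid diene in a [4+2] cycloaddition of the ascaridole type, forming the C7–O and C10–O bonds of a 2,3-dioxabicyclo[2.2.2]octene. By the Curtin–Hammett principle the diene reacts through the half-chair in which C6–H is pseudo-axial: on that face neither diene terminus has an axial neighbour, whereas the other face carries the axial C11 methyl group and the branch, so oxygen enters anti to the C6 branch and C7 becomes (S), with oxygen trans to the branch. Triethylamine then removes the only bridgehead hydrogen, at C10, with cleavage of the O–O bond (Kornblum–DeLaMare rearrangement), which turns the C10 oxygen into the ketone and the C7 oxygen into the tertiary hydroxyl. Because C7 has no hydrogen, the rearrangement can run in one direction only. No ring of the target closes here; the peroxide bridge is transient and its C10 centre is destroyed. The new C7 stereocentre is under substrate control by C6. The step needs cycloaddition to outrun the ene reaction, which the homoannular cisoid diene secures, and it needs facial selectivity, which the branch and the gem-dimethyl group secure together. The dioxolane is inert to both stages.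

Step 7
Reactants: 12 (4S,5S)-4-hydroxy-4,6,6-trimethyl-5-[2-(2-methyl-1,3-dioxolan-2-yl)ethyl]cyclohex-2-en-1-one
Product: 13 (3S,4S)-4-hydroxy-2,2,4-trimethyl-3-[2-(2-methyl-1,3-dioxolan-2-yl)ethyl]cyclohexan-1-one
Conditions: H2 (1 atm), Pd/C (5%), EtOAc, rt
Reagents that add atoms: none
Why: Heterogeneous hydrogenation of the disubstituted enone double bond; the hindered ketone, the dioxolane and the tertiary alcohol are inert in a neutral solvent and no stereocentre is formed.

Step 8
Reactants: 13 (3S,4S)-4-hydroxy-2,2,4-trimethyl-3-[2-(2-methyl-1,3-dioxolan-2-yl)ethyl]cyclohexan-1-one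
Product: 14 (4S,5S)-4-hydroxy-4,6,6-trimethyl-5-[2-(2-methyl-1,3-dioxolan-2-yl)ethyl]cyclohex-1-en-1-yl trifluoromethanesulfonate
Conditions: LiN(iPr)2 (2.1 equiv), THF, −78 °C; N-(5-chloropyridin-2-yl)bis(trifluoromethanesulfonimide) (1.05 equiv), −78 → −20 °C
Reagents that add atoms: N-(5-chloropyridin-2-yl)bis(trifluoromethanesulfonimide), O=S(=O)(N(c1ccc(Cl)cn1)S(=O)(=O)C(F)(F)F)C(F)(F)F
Why: The ketone is flanked by the quaternary C11 and can enolise only towards C9; two equivalents of base give the alkoxide–enolate, and at low temperature the enolate oxygen is sulfonylated in preference to the hindered tertiary alkoxide (enol triflate formation).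

Step 9
Reactants: 14 (4S,5S)-4-hydroxy-4,6,6-trimethyl-5-[2-(2-methyl-1,3-dioxolan-2-yl)ethyl]cyclohex-1-en-1-yl trifluoromethanesulfonate
Product: 15 (1S,6S)-4-bromo-1,5,5-trimethyl-6-[2-(2-methyl-1,3-dioxolan-2-yl)ethyl]cyclohex-3-en-1-ol
Conditions: Ni(cod)2 (10 mol%), LiBr, DMA–THF, rt
Reagents that add atoms: lithium bromide, [Li+].[Br-]
Why: Nickel-catalysed triflate-to-bromide exchange on an alkenyl triflate (oxidative addition to zerovalent nickel, halide exchange, reductive elimination) gives the vinyl bromide with the double bond fixed at C9=C10. No carbocation is formed beside the quaternary centre, so methyl migration and transannular capture by the C7 hydroxyl are avoided.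

Step 10
Reactants: 15 (1S,6S)-4-bromo-1,5,5-trimethyl-6-[2-(2-methyl-1,3-dioxolan-2-yl)ethyl]cyclohex-3-en-1-ol
Product: 16 (1S,2S,4S)-4-bromo-1,3,3-trimethyl-2-[2-(2-methyl-1,3-dioxolan-2-yl)ethyl]cyclohexan-1-ol
Conditions: Mn(dpm)3 (10 mol%), PhSiH3, t-BuOOH, i-PrOH, 22 °C
Reagents that add atoms: none
Why: Hydrogen-atom-transfer hydrogenation: a hydrogen atom adds to C9 to give the α-bromo radical at C10, which keeps its halogen and accepts the second hydrogen axially from the α face, where only C6–H and C8–H are 1,3-diaxial. Bromine therefore ends equatorial, cis to the C7 methyl group (10S); this method reduces vinyl halides without the loss of halogen seen in palladium-catalysed hydrogenation.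

Step 11
Reactants: 16 (1S,2S,4S)-4-bromo-1,3,3-trimethyl-2-[2-(2-methyl-1,3-dioxolan-2-yl)ethyl]cyclohexan-1-ol
Product: 18 (4aS,6S,8aS)-6-bromo-2,5,5,8a-tetramethyl-4a,5,6,7,8,8a-hexahydro-4H-chromene, via hydroxy ketone 17 (not isolated)
Conditions: PPTS, acetone–H2O, 50 °C; then PPTS (cat.), benzene, reflux, 4 Å molecular sieves
Reagents that add atoms: none
Why: Acetal hydrolysis frees the methyl ketone, which the C7 hydroxyl captures as the six-membered lactol; acid-catalysed dehydration with removal of water gives the endocyclic trisubstituted enol ether, the more stable regioisomer (cyclodehydration). The trans ring fusion follows from the fixed C6 and C7 centres, and the secondary bromide is stable to mild acid.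

Step 12
Reactants: 18 (4aS,6S,8aS)-6-bromo-2,5,5,8a-tetramethyl-4a,5,6,7,8,8a-hexahydro-4H-chromene
Product: 20 (5aS,7S,9aS)-7-bromo-3,6,6,9a-tetramethyl-2-methylidene-2,5,5a,6,7,8,9,9a-octahydro-1-benzoxepine, via chlorocyclopropane 19 (not isolated)
Conditions: CH3CHCl2, n-BuLi, Et2O, −40 °C → rt; then Et3N, toluene, 80 °C
Reagents that add atoms: 1,1-dichloroethane, CC(Cl)Cl
Why: The chloro(methyl)carbenoid from 1,1-dichloroethane and n-BuLi cyclopropanates the nucleophilic enol ether; the adduct with chlorine endo opens by disrotatory electrocyclic ring opening with loss of chloride (halocyclopropane ring expansion) to an oxygen-stabilised allyl cation in the seven-membered ring. The amine then removes a proton from the methyl group on the oxocarbenium carbon C2, so the inserted carbon becomes C3 with its methyl group and C3=C4 and C1=C2 appear together. n-BuLi is consumed by the far more acidic dichloroethane before it can attack the neopentyl bromide.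

Step 13
Reactants: 20 (5aS,7S,9aS)-7-bromo-3,6,6,9a-tetramethyl-2-methylidene-2,5,5a,6,7,8,9,9a-octahydro-1-benzoxepine
Product: 22 (5aS,7S,9aS)-7-bromo-2-(dibromomethylidene)-3,6,6,9a-tetramethyl-2,5,5a,6,7,8,9,9a-octahydro-1-benzoxepine, via bromodiene 21 (not isolated)
Conditions: Br2 (1.0 equiv), CH2Cl2, −78 °C, then DBU; repeated once (Br2, then DBU), −78 → 0 °C
Reagents that add atoms: bromine, BrBr
Why: Bromine attacks the enol-ether terminus C1, the position that gives a cation stabilised by oxygen and by C3=C4, and DBU removes HBr; a second cycle on the bromo enol ether gives the 1,1-dibromide (bromination–dehydrobromination of enol ethers). Going through the dibromide makes the geometry of the first bromination irrelevant and deactivates the enol ether for the next step; the equatorial C10 bromide has no anti-periplanar hydrogen and resists elimination.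

Step 14
Reactants: 22 (5aS,7S,9aS)-7-bromo-2-(dibromomethylidene)-3,6,6,9a-tetramethyl-2,5,5a,6,7,8,9,9a-octahydro-1-benzoxepine
Product: 23 (3R,4R,6S,7S,10S)-3,4-epoxide of 22 (epoxide oxygen on the α face, anti to the C7 methyl group; 1,1-dibromomethylidene at C2)
Conditions: dimethyldioxirane, acetone–CH2Cl2, −20 → 0 °C
Reagents that add atoms: dimethyldioxirane, CC1(C)OO1
Why: The electrophilic dioxirane selects the trisubstituted C3=C4 bond over the enol ether, which two halogens have made electron-poor, and is expected to approach from the α face because the axial C7 methyl group projects over the β face of ring B, giving the (3R,4R)-epoxide. Neutral, anhydrous conditions preserve the acid-labile alkenyl epoxide.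

Step 15
Reactants: 23 (3R,4R,6S,7S,10S)-3,4-epoxide of 22
Product: 24 target, (1E,3R,4R,6S,7S,10S)-configured 1,10-dibromo-3,4-epoxy oxepane (numbering of this proposal)
Conditions: Pd(PPh3)4 (5 mol%), Bu3SnH (1.05 equiv), toluene, rt
Reagents that add atoms: none
Why: Palladium-catalysed hydrogenolysis of a 1,1-dibromoalkene with a tin hydride is selective for the less hindered C–Br bond; here that is the bromine cis to the ring oxygen, since the other is pressed against the quaternary C3. Oxidative addition, hydride transfer and reductive elimination with retention leave the (E)-bromide; one equivalent of hydride and the absence of a radical initiator spare the C10 bromide.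

## Compound list

1 | 4,4-dimethylcyclohex-2-en-1-one | CC1(C)CCC(=O)C=C1 | starting material
2 | 4,4-dimethylcyclohexa-2,5-dien-1-one | CC1(C)C=CC(=O)C=C1 | intermediate
3 | 2-(2-bromoethyl)-2-methyl-1,3-dioxolane | CC1(CCBr)OCCO1 | starting material
4 | [2-(2-methyl-1,3-dioxolan-2-yl)ethyl]magnesium bromide | CC1(CC[Mg]Br)OCCO1 | intermediate
5 | bis[2-(2-methyl-1,3-dioxolan-2-yl)ethyl]zinc | CC1(CC[Zn]CCC2(C)OCCO2)OCCO1 | intermediate
6 | (5R)-4,4-dimethyl-5-[2-(2-methyl-1,3-dioxolan-2-yl)ethyl]cyclohex-2-en-1-one | CC1(C)C=CC(=O)C[C@H]1CCC2(C)OCCO2 | intermediate
7 | (5R)-4,4,6-trimethyl-5-[2-(2-methyl-1,3-dioxolan-2-yl)ethyl]cyclohex-2-en-1-one, both C6 epimers | CC1(C)C=CC(=O)C(C)[C@H]1CCC2(C)OCCO2 | intermediate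
8 | (3S)-2,4,4-trimethyl-3-[2-(2-methyl-1,3-dioxolan-2-yl)ethyl]cyclohexa-1,5-dien-1-yl trifluoromethanesulfonate | CC1(C)C=CC(OS(=O)(=O)C(F)(F)F)=C(C)[C@H]1CCC2(C)OCCO2 | intermediate
9 | 2-methyl-2-{2-[(1R)-2,6,6-trimethylcyclohexa-2,4-dien-1-yl]ethyl}-1,3-dioxolane | CC1(C)C=CC=C(C)[C@H]1CCC2(C)OCCO2 | intermediate
10 | dioxygen | O=O | starting material
11 | (1S,4R,7S)-1,8,8-trimethyl-7-[2-(2-methyl-1,3-dioxolan-2-yl)ethyl]-2,3-dioxabicyclo[2.2.2]oct-5-ene | CC1(C)[C@H]2C=C[C@](C)(OO2)[C@H]1CCC3(C)OCCO3 | intermediate
12 | (4S,5S)-4-hydroxy-4,6,6-trimethyl-5-[2-(2-methyl-1,3-dioxolan-2-yl)ethyl]cyclohex-2-en-1-one | CC1(C)C(=O)C=C[C@](C)(O)[C@H]1CCC2(C)OCCO2 | intermediate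
13 | (3S,4S)-4-hydroxy-2,2,4-trimethyl-3-[2-(2-methyl-1,3-dioxolan-2-yl)ethyl]cyclohexan-1-one | CC1(C)C(=O)CC[C@](C)(O)[C@H]1CCC2(C)OCCO2 | intermediate
14 | (4S,5S)-4-hydroxy-4,6,6-trimethyl-5-[2-(2-methyl-1,3-dioxolan-2-yl)ethyl]cyclohex-1-en-1-yl trifluoromethanesulfonate | CC1(C)C(OS(=O)(=O)C(F)(F)F)=CC[C@](C)(O)[C@H]1CCC2(C)OCCO2 | intermediate
15 | (1S,6S)-4-bromo-1,5,5-trimethyl-6-[2-(2-methyl-1,3-dioxolan-2-yl)ethyl]cyclohex-3-en-1-ol | CC1(C)C(Br)=CC[C@](C)(O)[C@H]1CCC2(C)OCCO2 | intermediate
16 | (1S,2S,4S)-4-bromo-1,3,3-trimethyl-2-[2-(2-methyl-1,3-dioxolan-2-yl)ethyl]cyclohexan-1-ol | CC1(C)[C@@H](Br)CC[C@](C)(O)[C@H]1CCC2(C)OCCO2 | intermediate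
17 | 4-[(1S,3S,6S)-3-bromo-6-hydroxy-2,2,6-trimethylcyclohexyl]butan-2-one | CC1(C)[C@@H](Br)CC[C@](C)(O)[C@H]1CCC(C)=O | intermediate
18 | (4aS,6S,8aS)-6-bromo-2,5,5,8a-tetramethyl-4a,5,6,7,8,8a-hexahydro-4H-chromene | CC1(C)[C@@H](Br)CC[C@]2(C)OC(C)=CC[C@@H]12 | intermediate
19 | chloro(methyl)cyclopropane adduct of 18 across the enol-ether double bond (mixture of cyclopropane stereoisomers) | CC1(C)[C@@H](Br)CC[C@]2(C)OC3(C)C(C[C@@H]12)C3(C)Cl | intermediate
20 | (5aS,7S,9aS)-7-bromo-3,6,6,9a-tetramethyl-2-methylidene-2,5,5a,6,7,8,9,9a-octahydro-1-benzoxepine | CC1(C)[C@@H](Br)CC[C@]2(C)OC(=C)C(C)=CC[C@@H]12 | intermediate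
21 | (2Z,5aS,7S,9aS)-7-bromo-2-(bromomethylidene)-3,6,6,9a-tetramethyl-2,5,5a,6,7,8,9,9a-octahydro-1-benzoxepine | CC1(C)[C@@H](Br)CC[C@]2(C)O/C(=C\Br)C(C)=CC[C@@H]12 | intermediate
22 | (5aS,7S,9aS)-7-bromo-2-(dibromomethylidene)-3,6,6,9a-tetramethyl-2,5,5a,6,7,8,9,9a-octahydro-1-benzoxepine | CC1(C)[C@@H](Br)CC[C@]2(C)OC(=C(Br)Br)C(C)=CC[C@@H]12 | intermediate
23 | (3R,4R,6S,7S,10S)-3,4-epoxide of 22, epoxide anti to the C7 methyl group | CC1(C)[C@@H](Br)CC[C@]2(C)OC(=C(Br)Br)[C@]3(C)O[C@@H]3C[C@@H]12 | intermediate
24 | target: (1E,3R,4R,6S,7S,10S)-1,10-dibromo-3,4-epoxy-2-methylidene oxepane fused to ring A (numbering of this proposal) | CC1(C)[C@@H](Br)CC[C@]2(C)O/C(=C/Br)[C@]3(C)O[C@@H]3C[C@@H]12 | target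

Total step count: 15. Longest linear sequence: 15 steps (1 to 24); bromide 3 and dioxygen 10 are purchased and enter at steps 2 and 6.

## Steps least certain to work

**Step 6 (key step).** An ene reaction at the C7 methyl group or at C6–H may compete with the cycloaddition, and some oxygen may enter syn to the branch if the other half-chair reacts. The base-induced fragmentation may also be slow, because the only bridgehead hydrogen sits beside the quaternary C11 and is hard for the amine to reach, which leaves the peroxide to decompose. Fallback: setting out from 11, kept cold and not exposed to base, the O–O bond is reduced with zinc dust in acetic acid–CH2Cl2 to the cis-enediol F1. The secondary allylic hydroxyl of F1 is then oxidised with MnO2, which returns to 12. This redox pair replaces the rearrangement and does not depend on the acidity of C10–H.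

**Step 2.** Alkyl transfer to a β-carbon next to the quaternary centre may be slow, and residual magnesium halide may drive a racemic background addition that erodes the enantiomeric purity. Fallback: setting out from 2, a copper-catalysed addition of Grignard reagent 4 (CuBr·SMe2, Me3SiCl, THF, −78 °C) gives the racemic enone F2. A Corey–Bakshi–Shibata reduction of F2 under catalyst control (catecholborane, the oxazaborolidine enantiomer that gives the (1S)-carbinol) converts the two ring enantiomers into the diastereomeric allylic alcohols F3 and F4, which are separated on silica. MnO2 oxidation of the (1S,5R)-alcohol F3 returns to 6; the carbinol centre serves only as a handle and is removed again.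

**Step 12.** The short-lived carbenoid may be captured inefficiently by a valuable alkene. The cyclopropane epimer with chlorine exo cannot undergo the disrotatory opening and is lost. The cation may lose a proton from C5 instead of the C2 methyl group, or the exocyclic double bond may migrate into the ring under traces of acid. Fallback: setting out from 18, dibromocarbene (CHBr3, KOt-Bu, pentane, 0 °C) gives the dibromocyclopropane F5, in which one bromine is necessarily endo. Opening in toluene with Et3N gives the 3-bromo-2-methylidene oxepine F6, and a Negishi coupling of F6 with MeZnCl and Pd(PPh3)4 installs the C3 methyl group and returns to 20.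

**Step 13.** Once the enol ether carries one bromine, addition of bromine to C3=C4 may compete. After attack at C1 the cation may lose a proton from C5 and leave an allylic bromide instead of the bromo enol ether. Fallback: setting out from 20, ozonolysis of the exocyclic enol-ether bond (one equivalent of O3, CH2Cl2–pyridine, −78 °C; Me2S) gives the unsaturated ε-lactone F7. A Ramirez-type dibromo-olefination of the lactone carbonyl of F7 (CBr4, PPh3, toluene, reflux) returns to 22 without any electrophilic bromination of the diene.

**Step 14.** Facial selectivity may be poor because the seven-membered ring is flexible, and the oxidant may attack the enol ether despite its two halogens. Fallback for the facial problem: setting out from 22, NBS in aqueous acetone gives the bromohydrin F8, with the bromonium ion on the face the oxidant would have chosen and water entering at the tertiary C3 from the other. K2CO3 in methanol then closes the epoxide with inversion at C4. The oxygen thus appears on the face opposite to that of direct epoxidation, which reaches 23 if the direct oxidation favours the β face.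

**Step 15.** Zerovalent palladium may ionise the alkenyl epoxide to an allyl complex that is then reduced. The second bromine may also be removed, or a radical chain may reduce the C10 bromide. Fallback: the order is exchanged. Setting out from 22, the same palladium-catalysed hydrogenolysis is run before any epoxide is present and gives the (E)-bromodiene F9. Dimethyldioxirane oxidation of F9 at C3=C4 then gives 24; the price is a smaller reactivity gap between the two double bonds in the oxidation.

## Further compounds

F1 | step 6 | (1S,4R,6S)-1,5,5-trimethyl-6-[2-(2-methyl-1,3-dioxolan-2-yl)ethyl]cyclohex-2-ene-1,4-diol | CC1(C)[C@H](O)C=C[C@](C)(O)[C@H]1CCC2(C)OCCO2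
F2 | step 2 | racemic 4,4-dimethyl-5-[2-(2-methyl-1,3-dioxolan-2-yl)ethyl]cyclohex-2-en-1-one | CC1(C)C=CC(=O)CC1CCC2(C)OCCO2
F3 | step 2 | (1S,5R)-4,4-dimethyl-5-[2-(2-methyl-1,3-dioxolan-2-yl)ethyl]cyclohex-2-en-1-ol | CC1(C)C=C[C@@H](O)C[C@H]1CCC2(C)OCCO2
F4 | step 2 | (1S,5S)-4,4-dimethyl-5-[2-(2-methyl-1,3-dioxolan-2-yl)ethyl]cyclohex-2-en-1-ol | CC1(C)C=C[C@@H](O)C[C@@H]1CCC2(C)OCCO2
F5 | step 12 | dibromocyclopropane adduct of 18 across the enol-ether double bond | CC1(C)[C@@H](Br)CC[C@]2(C)OC3(C)C(C[C@@H]12)C3(Br)Br
F6 | step 12 | (5aS,7S,9aS)-3,7-dibromo-6,6,9a-trimethyl-2-methylidene-2,5,5a,6,7,8,9,9a-octahydro-1-benzoxepine | CC1(C)[C@@H](Br)CC[C@]2(C)OC(=C)C(Br)=CC[C@@H]12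
F7 | step 13 | (5aS,7S,9aS)-7-bromo-3,6,6,9a-tetramethyl-5,5a,6,7,8,9-hexahydro-1-benzoxepin-2(9aH)-one | CC1(C)[C@@H](Br)CC[C@]2(C)OC(=O)C(C)=CC[C@@H]12
F8 | step 14 | bromohydrin of 22: C3 hydroxyl on the α face, C4 bromine on the β face | CC1(C)[C@@H](Br)CC[C@]2(C)OC(=C(Br)Br)[C@](C)(O)[C@@H](Br)C[C@@H]12
F9 | step 15 | (2E,5aS,7S,9aS)-7-bromo-2-(bromomethylidene)-3,6,6,9a-tetramethyl-2,5,5a,6,7,8,9,9a-octahydro-1-benzoxepine | CC1(C)[C@@H](Br)CC[C@]2(C)O/C(=C/Br)C(C)=CC[C@@H]12
A1 | alternative 1 | epoxy ε-lactone (oxepan-2-one with the C3–C4 epoxide) | CC1(C)[C@@H](Br)CC[C@]2(C)OC(=O)[C@]3(C)O[C@@H]3C[C@@H]12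
A2 | alternative 1 | α,β-epoxy decalone with C2 bonded to C7 | CC1(C)[C@@H](Br)CC[C@]2(C)C(=O)[C@]3(C)O[C@@H]3C[C@@H]12
A3 | alternative 2 | keto ester: C7 ketone, C11 gem-dimethyl, C6 acetate arm cis to the C10 silyloxy group | CC1(C)[C@@H](O[Si](C)(C)C(C)(C)C)CCC(=O)[C@H]1CC(=O)OC(C)(C)C
A4 | alternative 2 | (4S)-4-(tert-butyldimethylsilyloxy)-3-methylcyclohex-2-en-1-one | CC1=CC(=O)CC[C@@H]1O[Si](C)(C)C(C)(C)C
A5 | alternative 3 | 2-(bromomethyl)-3-methyl oxepene fused to ring A | CC1(C)[C@@H](Br)CC[C@]2(C)O[C@H](CBr)C(C)=CC[C@@H]12
A6 | alternative 3 | tertiary vinyl ether at C7 with a (Z)-vinylsilane on the C6 arm | CC1(C)[C@@H](Br)CC[C@](C)(OC=C)[C@H]1C/C=C(/C)[Si](C)(C)C
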